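(The rate constants are those of an exercise; the flask was simulated.)

Count the by-product, not the target, when you want to know what the unused reagent in this flask is doing.

starting material 0.17 M; reagent 1.05 equiv; free catalyst 2 mol%; time 2.5 h

- part of the starting material that has reacted at 2.5 h
- share of the unused reagent that is free and not bound as idle adduct, at 2.5 h

- for by-product the idle adduct is counted in
- run time (flask): 2.5 h

    starting material + free catalyst ⇌ catalyst intermediate A (K1 = 120 M⁻¹, k1 = 17.8 M⁻¹ min⁻¹)
    catalyst intermediate A → catalyst intermediate B (k2 = 155 min⁻¹)
    reagent + catalyst intermediate B ⇌ catalyst intermediate C (K3 = 270 M⁻¹, k3 = 195 M⁻¹ min⁻¹)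
    catalyst intermediate C ⇌ by-product + catalyst intermediate D (K4 = 0.28 M, k4 = 25.3 min⁻¹)
    catalyst intermediate D → free catalyst + target (k5 = 1.97 min⁻¹)
    reagent + by-product ⇌ idle adduct, settled at all times (K6 = 39.2 M⁻¹)

The forward rate of the first step, with the way back not counted and its partners held at their charge, gives the starting material a half-life of 0.19 h, short against the run of 2.5 h. Kept up, that rate gives a ceiling of >99.9% for c, and I commit to a flask close to complete.

The idle adduct is kept at balance with the adduct constant K, 39.2 M⁻¹, so its concentration is K times free reagent times free by-product W. Free reagent cancels from the share, leaving f = 1/(1 + KW).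

Both bounds take this flask as complete. If no reagent were bound, W would equal the starting charge and f would be 13.05%, a lower bound. If all the unused reagent, 0.00850 M, were bound, W would fall by that much and f would be 13.64%, an upper bound. Now iterate: put the lower bound back, so that the bound part of the reagent takes W to 0.163 M, and this iterated free share of the unused reagent comes to 13.56%.

The forecast, on the ground “I treated the cycle as quasi-steady”, gives 99.7% and 13.6%, the second inside this bracket.

The flask gives 99.6% and 13.7%, which is 0.10 percentage points above 13.6% and level with the upper bound of 13.6%. At 2.50 h it holds 0.161 M of by-product, less than 0.163 M, and the same formula on that reading gives 13.7%.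

In the neighbour flask charged with 0.420 equiv of reagent, reagent is the limiting reagent, so W should approach the reagent charge, 0.0714 M, and f should be 26.3%. At 2.50 h that neighbour flask holds 0.0714 M of by-product and 0% of its reagent charge, has a free share of 26.3%, and has used 44.0% of its starting material.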